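**Retrosynthetic overview**

1. Feature: the bridge methine carbon joins two identical, fully substituted phloroglucinol rings, so it is flanked by four ortho oxygens and is not a stereocentre. It also carries a CH2–CH(CH3)2 chain, and the CH2–CH bond of that chain lies outside the congestion.
2. Last disconnections: the two aryl–prenyl bonds (C-prenylation at the single free ring carbon of each ring of 12), then six O–CH3 bonds and two aryl–acetyl bonds (Friedel–Crafts acylation of hexamethyl ether 10, done before demethylation).
3. Key disconnection: the CH2–CH(CH3)2 bond of 10, formed by adding an isopropyl radical (from the N-hydroxyphthalimide ester 9 of isobutyric acid) to the =CH2 terminus of 1,1-bis(2,4,6-trimethoxyphenyl)ethene 7; hydrogen-atom transfer then sets the methine.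
4. Alkene 7 comes from hexamethoxybenzophenone 5 (MeLi, then dehydration); 5 comes from 2,4,6-trimethoxyphenyllithium and 2,4,6-trimethoxybenzaldehyde, followed by oxidation of the benzhydrol.
5. No ring is formed: the two benzene rings are bought as 1,3,5-trimethoxybenzene and 2,4,6-trimethoxybenzaldehyde.

Key step: step 6

Remark: the target has no stereocentre. The two aryl groups are joined on a carbon without α-hydrogens and the methyl group is added afterwards, because an aryl methyl ketone flanked by two ortho-methoxy groups would be prone to enolisation by a hindered aryllithium.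

**Route**

Step 1
Reactants: 1 1,3,5-trimethoxybenzene; 2 2,4,6-trimethoxybenzaldehyde
Product: 4 bis(2,4,6-trimethoxyphenyl)methanol, via 2,4,6-trimethoxyphenyllithium 3 (not isolated)
Conditions: 1, n-BuLi, TMEDA, THF, 0 °C → rt; then 2, −78 °C → rt; H2O
Reagents that add atoms: none
Why: Directed ortho-lithiation of 1 between two methoxy groups gives 3, and 1,2-addition of an aryllithium to an aromatic aldehyde is the standard route to a benzhydrol; aldehyde 2 has no α-hydrogens, so enolisation cannot compete.

Step 2
Reactants: 4 bis(2,4,6-trimethoxyphenyl)methanol
Product: 5 bis(2,4,6-trimethoxyphenyl)methanone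
Conditions: (n-Pr4N)RuO4 (cat.), N-methylmorpholine N-oxide, 4 Å MS, CH2Cl2, rt
Reagents that add atoms: none
Why: Ley–Griffith oxidation of a secondary benzylic alcohol runs under neutral conditions, which avoids the acid that would ionise this very electron-rich benzhydrol to its carbenium ion.

Step 3
Reactants: 5 bis(2,4,6-trimethoxyphenyl)methanone
Product: 6 1,1-bis(2,4,6-trimethoxyphenyl)ethanol
Conditions: MeLi, THF, 0 °C → rt; H2O
Reagents that add atoms: methyllithium, [Li]C
Why: 1,2-Addition of the small, hard methyllithium to a diaryl ketone without α-hydrogens cannot be diverted by enolisation, and a carbonyl flanked by four ortho-methoxy groups (smaller than methyl and able to coordinate lithium) should still be open to so small a nucleophile.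

Step 4
Reactants: 6 1,1-bis(2,4,6-trimethoxyphenyl)ethanol
Product: 7 1,1-bis(2,4,6-trimethoxyphenyl)ethene
Conditions: TsOH·H2O (cat.), 4 Å MS, toluene, 60 °C; then Et3N
Reagents that add atoms: none
Why: Acid-catalysed E1 dehydration runs through the strongly stabilised diarylmethyl-type carbenium ion, whose only β-hydrogens are those of the methyl group, so 7 is the single possible alkene; the crowded cation centre disfavours dimerisation.

Step 5
Reactants: 8 isobutyric acid
Product: 9 1,3-dioxoisoindolin-2-yl 2-methylpropanoate
Conditions: N-hydroxyphthalimide, N,N'-diisopropylcarbodiimide, DMAP (cat.), CH2Cl2, rt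
Reagents that add atoms: N-hydroxyphthalimide, ON1C(=O)c2ccccc2C1=O
Why: Steglich-type carbodiimide esterification of a carboxylic acid with N-hydroxyphthalimide is the routine preparation of redox-active esters.

Step 6
Reactants: 7 1,1-bis(2,4,6-trimethoxyphenyl)ethene; 9 1,3-dioxoisoindolin-2-yl 2-methylpropanoate
Product: 10 1,1-bis(2,4,6-trimethoxyphenyl)-3-methylbutane
Conditions: Ru(bpy)3Cl2·6H2O (cat.), Hantzsch ester (diethyl 2,6-dimethyl-1,4-dihydropyridine-3,5-dicarboxylate), i-Pr2NEt, degassed DMF, blue LEDs (450 nm), rt
Reagents that add atoms: none
Why: Under blue light the excited Ru(bpy)3 dication is quenched reductively by the Hantzsch ester (or the amine), and the reduced ruthenium complex passes one electron to ester 9, whose radical anion fragments to phthalimide anion, CO2 and the isopropyl radical. This secondary alkyl radical adds to the unsubstituted =CH2 carbon of 7, forming the CH2–CH(CH3)2 bond and a diarylmethyl radical, which is capped by hydrogen-atom transfer from the Hantzsch ester or its radical cation to give the bridge methine. The closest known reaction type is the reductive decarboxylative Giese-type hydroalkylation of styrenes and 1,1-diarylethenes with N-acyloxyphthalimides under photoredox catalysis. No ring is closed and no stereocentre is created, because the new methine carries two identical aryl groups. The step needs regioselectivity for the terminal carbon, secured by the open CH2 position next to an internal carbon shielded by four ortho-methoxy groups and by the benzylic stabilisation of the adduct radical; it also needs the electron-rich alkene to survive, secured by reductive radical generation with the Hantzsch ester as the preferred quencher and by the amine base, which keeps the medium free of acid. The congested carbon therefore receives only a hydrogen atom and never a carbon substituent.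

Step 7
Reactants: 10 1,1-bis(2,4,6-trimethoxyphenyl)-3-methylbutane
Product: 11 1,1-bis(3-acetyl-2,4,6-trimethoxyphenyl)-3-methylbutane
Conditions: Ac2O (2.4 equiv), Sc(OTf)3 (cat.), MeNO2, 0 °C → rt
Reagents that add atoms: acetic anhydride, CC(=O)OC(C)=O
Why: Friedel–Crafts acylation at a ring CH flanked by two methoxy groups has the reactivity of 1,3,5-trimethoxybenzene, and the first acetyl group deactivates its ring so that each ring should be acylated once; acylating at the methyl ether stage keeps free ortho-phenols, and with them xanthene closure, out of the acidic medium.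

Step 8
Reactants: 11 1,1-bis(3-acetyl-2,4,6-trimethoxyphenyl)-3-methylbutane
Product: 12 1,1-bis(3-acetyl-2,4,6-trihydroxyphenyl)-3-methylbutane
Conditions: BBr3 (excess), CH2Cl2, −78 °C → rt; then H2O, 0 °C
Reagents that add atoms: none
Why: Lewis-acid cleavage of aryl methyl ethers by BBr3 is assisted by chelation for the four methoxy groups ortho to the acetyl groups, and the boron-complexed acyl groups make the rings poor bases, so ipso-protonation and cleavage at the bridge are disfavoured.

Step 9
Reactants: 12 1,1-bis(3-acetyl-2,4,6-trihydroxyphenyl)-3-methylbutane; 13 prenyl bromide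
Product: 14 1,1-bis[3-acetyl-2,4,6-trihydroxy-5-(3-methylbut-2-enyl)phenyl]-3-methylbutane (target)
Conditions: 13 (2.2 equiv), KOH (10% aq.), 0 °C
Reagents that add atoms: none
Why: SN2 C-alkylation of the ambident acylphloroglucinol phenolate in water, where hydrogen bonding shields the oxygens, should direct the soft allylic bromide to the one remaining nucleophilic ring carbon of each ring.

**Compound list**

1 | 1,3,5-trimethoxybenzene | COc1cc(OC)cc(OC)c1 | starting material
2 | 2,4,6-trimethoxybenzaldehyde | COc1cc(OC)c(C=O)c(OC)c1 | starting material
3 | 2,4,6-trimethoxyphenyllithium | [Li]c1c(OC)cc(OC)cc1OC | intermediate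
4 | bis(2,4,6-trimethoxyphenyl)methanol | OC(c1c(OC)cc(OC)cc1OC)c1c(OC)cc(OC)cc1OC | intermediate
5 | bis(2,4,6-trimethoxyphenyl)methanone | O=C(c1c(OC)cc(OC)cc1OC)c1c(OC)cc(OC)cc1OC | intermediate
6 | 1,1-bis(2,4,6-trimethoxyphenyl)ethanol | CC(O)(c1c(OC)cc(OC)cc1OC)c1c(OC)cc(OC)cc1OC | intermediate
7 | 1,1-bis(2,4,6-trimethoxyphenyl)ethene | C=C(c1c(OC)cc(OC)cc1OC)c1c(OC)cc(OC)cc1OC | intermediate
8 | isobutyric acid | CC(C)C(=O)O | starting material
9 | 1,3-dioxoisoindolin-2-yl 2-methylpropanoate | CC(C)C(=O)ON1C(=O)c2ccccc2C1=O | intermediate
10 | 1,1-bis(2,4,6-trimethoxyphenyl)-3-methylbutane | COc1cc(OC)c(C(CC(C)C)c2c(OC)cc(OC)cc2OC)c(OC)c1 | intermediate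
11 | 1,1-bis(3-acetyl-2,4,6-trimethoxyphenyl)-3-methylbutane | CC(=O)c1c(OC)cc(OC)c(C(CC(C)C)c2c(OC)cc(OC)c(C(C)=O)c2OC)c1OC | intermediate
12 | 1,1-bis(3-acetyl-2,4,6-trihydroxyphenyl)-3-methylbutane | CC(=O)c1c(O)cc(O)c(C(CC(C)C)c2c(O)cc(O)c(C(C)=O)c2O)c1O | intermediate
13 | prenyl bromide (1-bromo-3-methylbut-2-ene) | CC(C)=CCBr | starting material
14 | 1,1-bis[3-acetyl-2,4,6-trihydroxy-5-(3-methylbut-2-enyl)phenyl]-3-methylbutane | CC(=O)c1c(O)c(CC=C(C)C)c(O)c(C(CC(C)C)c2c(O)c(CC=C(C)C)c(O)c(C(C)=O)c2O)c1O | target

**Step count**

Total steps: 9. Longest linear sequence: 8 steps (steps 1–4, then 6–9); step 5 is a one-step branch.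

**Steps most likely to fail**

Step 6 (key step). The isopropyl radical may be quenched by hydrogen transfer from the Hantzsch ester faster than it adds to the twisted, electron-rich alkene. The alkene may also be lost by protonation and hydride reduction to the 1,1-diarylethane. The fallback is ionic and sets out from 4. Treatment of 4 with methallyltrimethylsilane and catalytic BF3·OEt2 in CH2Cl2 at −78 °C should ionise the benzhydrol to the stabilised diarylcarbenium ion, which is captured in a Hosomi–Sakurai-type allylation to give 4,4-bis(2,4,6-trimethoxyphenyl)-2-methylbut-1-ene F1. Hydrogenation of the 1,1-disubstituted alkene (H2, Pd/C, EtOAc, rt) then gives the isobutyl chain, and the fallback comes back to the route at 10.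

Step 9. O-alkylation may compete, a second dearomatising alkylation may occur at an already substituted ring carbon, and base may cleave the aryl–CH bond at the bridge by a retro-Michael (quinone-methide) fragmentation. The fallback sets out from 12 and replaces the SN2 alkylation by a Tsuji–Trost C-prenylation: prenyl methyl carbonate and Pd(PPh3)4 (cat.) in THF at rt. The methoxide released from the carbonate is the only base. O-prenyl ethers are re-ionised by the catalyst, so material should funnel to the C-prenylated arene, and the phenolate carbon attacks the unsubstituted terminus of the π-prenyl palladium complex. This gives 14 directly; no compound outside the list is formed on this way (F0).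

Step 7. An acylium ion or a proton may attack the bridge-bearing ring carbon, with loss of the stabilised benzylic cation and cleavage of the diarylmethine; a ring may also be acylated twice. The fallback sets out from 10 and avoids acid altogether. Double directed ortho-lithiation (n-BuLi, TMEDA, THF, 0 °C), once per ring at a CH between two methoxy groups, should give 1,1-bis(3-lithio-2,4,6-trimethoxyphenyl)-3-methylbutane F2. Acylation of F2 with N-methoxy-N-methylacetamide at −78 °C → rt, through the stable Weinreb chelate, gives the bis(methyl ketone), and the fallback comes back to the route at 11.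

**Further compounds**

F1 | step 6 | 4,4-bis(2,4,6-trimethoxyphenyl)-2-methylbut-1-ene | C=C(C)CC(c1c(OC)cc(OC)cc1OC)c1c(OC)cc(OC)cc1OC
F2 | step 7 | 1,1-bis(3-lithio-2,4,6-trimethoxyphenyl)-3-methylbutane | [Li]c1c(OC)cc(OC)c(C(CC(C)C)c2c(OC)cc(OC)c([Li])c2OC)c1OC
F0 | step 9 | none | none
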